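**Strategy.** The flavone is cut at the C4–C4a bond, so ring C is closed last by an intramolecular Friedel–Crafts acylation. The substrate is an (E)-3-aryl-3-aryloxy-2-methoxyacrylic acid in which O1–C2, the 3-methoxyl and ring B with its prenyl ether are already in place; its aryloxy part is ring A with two allyl ethers. Once the carboxyl group is activated, C4 can only attack the single unsubstituted ring A carbon next to O1 (C4a), ortho to the C5 oxygen and para to the C7 oxygen, because the other neighbour of O1 carries the C8 methoxyl. One operation thus builds the pyranone with fixed regiochemistry; deallylation finishes the synthesis.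

Key step: step 11

Assumption: 6, 14, 15 and 16 are drawn as E isomers (triflate or aryloxy group cis to the carbonyl group), the outcome expected from a chelated enolate and a stereoretentive substitution; any Z material would be carried along, since both isomers converge in step 11.

Abbreviations: allyl = prop-2-en-1-yl; prenyl = 3-methylbut-2-en-1-yl; MOM = methoxymethyl.

**Step 1**
Reactants: 1 methyl vanillate (methyl 4-hydroxy-3-methoxybenzoate); 2 prenyl bromide
Product: 3 methyl 3-methoxy-4-(prenyloxy)benzoate
Conditions: K2CO3, DMF, rt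
Reagents that add atoms: none
Why: Williamson ether synthesis, in which the phenoxide of 1 displaces bromide from the primary allylic halide (SN2) while the methyl ester is inert to K2CO3 in DMF.

**Step 2**
Reactants: 3 methyl 3-methoxy-4-(prenyloxy)benzoate; 4 methyl methoxyacetate
Product: 5 methyl 2-methoxy-3-[3-methoxy-4-(prenyloxy)phenyl]-3-oxopropanoate (racemic)
Conditions: 4 (1.5 equiv), LiN(SiMe3)2 (3 equiv), THF, −78 °C; then 3, −78 to 0 °C; then AcOH
Reagents that add atoms: none
Why: Crossed Claisen condensation, in which the lithium enolate of 4, formed completely at −78 °C, acylates the non-enolisable aryl ester and excess amide base drives the equilibrium by deprotonating the β-keto ester; the one stereocentre forms as a racemate and is erased in step 3.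

**Step 3**
Reactants: 5 methyl 2-methoxy-3-[3-methoxy-4-(prenyloxy)phenyl]-3-oxopropanoate
Product: 6 methyl (E)-2-methoxy-3-[3-methoxy-4-(prenyloxy)phenyl]-3-[(trifluoromethylsulfonyl)oxy]prop-2-enoate (triflate cis to CO2Me)
Conditions: NaH, THF, 0 °C; then PhNTf2, 0 °C to rt; then AcOH
Reagents that add atoms: N-phenylbis(trifluoromethanesulfonimide), O=S(=O)(N(c1ccccc1)S(=O)(=O)C(F)(F)F)C(F)(F)F
Why: O-Sulfonylation of a β-keto ester enolate, in which sodium chelation holds the enolate oxygen cis to the ester carbonyl so that triflyl transfer should give mainly the E enol triflate, and the mild triflyl donor leaves the prenyl ether untouched.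

**Step 4**
Reactants: 7 2,4,6-trihydroxybenzaldehyde
Product: 8 2,4-bis(allyloxy)-6-hydroxybenzaldehyde
Conditions: allyl bromide (2.1 equiv), K2CO3 (2.2 equiv), DMF, 0 °C to rt
Reagents that add atoms: allyl bromide, C=CCBr
Why: Regioselective Williamson etherification, in which the 4-OH and one ortho OH are alkylated while the last ortho OH stays hydrogen-bonded to the aldehyde and is poorly nucleophilic, the usual behaviour of acylphloroglucinols.

**Step 5**
Reactants: 8 2,4-bis(allyloxy)-6-hydroxybenzaldehyde
Product: 9 2,4-bis(allyloxy)-6-(methoxymethoxy)benzaldehyde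
Conditions: MOMCl, iPr2NEt, CH2Cl2, 0 to 40 °C
Reagents that add atoms: chloromethyl methyl ether, COCCl
Why: Acetal protection of the phenol by O-alkylation with the α-chloro ether; unlike an acyl or silyl group, the MOM group cannot migrate to the neighbouring oxygen set free in step 6.

**Step 6**
Reactants: 9 2,4-bis(allyloxy)-6-(methoxymethoxy)benzaldehyde
Product: 11 2,4-bis(allyloxy)-6-(methoxymethoxy)phenol, via aryl formate 10 (not isolated)
Conditions: mCPBA, CH2Cl2, 0 °C to rt; aq. Na2S2O3 wash; then K2CO3 (cat.), MeOH, 0 °C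
Reagents that add atoms: 3-chloroperoxybenzoic acid, OOC(=O)c1cccc(Cl)c1
Why: Baeyer–Villiger (Dakin-type) oxidation, in which the trioxygenated aryl group migrates much faster than the peracid epoxidises the monosubstituted allyl alkenes; the labile formate is methanolysed only after the oxidant is destroyed, so the oxidisable phenol never meets peracid.

**Step 7**
Reactants: 11 2,4-bis(allyloxy)-6-(methoxymethoxy)phenol
Product: 12 1,5-bis(allyloxy)-2-methoxy-3-(methoxymethoxy)benzene
Conditions: MeI, K2CO3, DMF, rt
Reagents that add atoms: iodomethane, CI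
Why: Williamson methylation of the only free phenol, which fixes the methoxyl on the oxygen that becomes C8–OMe.

**Step 8**
Reactants: 12 1,5-bis(allyloxy)-2-methoxy-3-(methoxymethoxy)benzene
Product: 13 3,5-bis(allyloxy)-2-methoxyphenol
Conditions: HCl (0.2 equiv), MeOH, 40 °C
Reagents that add atoms: none
Why: Acid-catalysed acetal exchange with methanol removes the MOM group as dimethoxymethane, while aryl allyl and aryl methyl ethers do not ionise in dilute methanolic HCl.

**Step 9**
Reactants: 13 3,5-bis(allyloxy)-2-methoxyphenol; 6 enol triflate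
Product: 14 methyl (E)-3-[3,5-bis(allyloxy)-2-methoxyphenoxy]-2-methoxy-3-[3-methoxy-4-(prenyloxy)phenyl]prop-2-enoate
Conditions: Cs2CO3, MeCN, rt to 50 °C
Reagents that add atoms: none
Why: Nucleophilic vinylic substitution by addition–elimination (oxa-Michael addition of the caesium phenoxide to the triflate-bearing β-carbon, then loss of triflate), the established route from β-sulfonyloxy or β-halo enoates to β-aryloxy acrylates; retention should place the aryloxy group cis to the ester.

**Step 10**
Reactants: 14 methyl ester
Product: 15 (E)-3-[3,5-bis(allyloxy)-2-methoxyphenoxy]-2-methoxy-3-[3-methoxy-4-(prenyloxy)phenyl]prop-2-enoic acid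
Conditions: LiOH, THF/MeOH/H2O, 40 °C; then 1 M HCl, 0 °C, to pH 4
Reagents that add atoms: lithium hydroxide, [Li+].[OH-]
Why: Saponification (BAc2), in which hydroxide attacks the ester carbonyl because the β-carbon is deactivated by its aryloxy, aryl and α-methoxy donors, and cold acidification to pH 4 spares the prenyl ether and the enol ether.

**Step 11**
Reactants: 15 (E)-acrylic acid
Product: 17 5,7-bis(allyloxy)-3,8-dimethoxy-2-[3-methoxy-4-(prenyloxy)phenyl]-4H-chromen-4-one, via acid chloride 16 (not isolated)
Conditions: 1-chloro-N,N,2-trimethylprop-1-en-1-amine, 2,6-di-tert-butyl-4-methylpyridine, CH2Cl2, 0 °C to rt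
Reagents that add atoms: none
Why: The α-chloroenamine turns the acid into acid chloride 16 under neutral conditions, and this push–pull acyl chloride should ionise readily to an acylium ion stabilised by the C2 aryloxy oxygen, the 3-methoxyl and ring B; the ring A carbon ortho to the ether oxygen attacks the acyl carbon and proton loss to the hindered pyridine restores the arene (intramolecular Friedel–Crafts acylation, the ring closure of the Ruhemann chromone synthesis from β-aryloxyacrylic acids). Ring C closes in a 6-exo-trig mode at the acyl carbon, with the C2=C3 double bond and the C8a–C4a arene bond inside the new ring. No stereocentre is formed. Regiochemistry is set by the substrate: of the two carbons ortho to O1, one carries the methoxyl that becomes C8–OMe, so only the carbon activated by the ortho C5 oxygen and the para C7 oxygen can become C4a. Only the E geometry (carboxyl cis to aryloxy) reaches that carbon, and Z material should equilibrate through the acylium ion, whose C2–C3 bond has single-bond character, faster than it closes a strained indenone onto the much less nucleophilic ring B. The neutral reagent and the pyridine buffer keep HCl away from the acid-labile prenyl and allyl ethers.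

**Step 12**
Reactants: 17 bis(allyl) flavone
Product: 18 5,7-dihydroxy-3,8-dimethoxy-2-[3-methoxy-4-(prenyloxy)phenyl]-4H-chromen-4-one (5,7-dihydroxy-3,8,3'-trimethoxy-4'-prenyloxyflavone)
Conditions: Pd(PPh3)4 (5 mol%), morpholine, THF, rt
Reagents that add atoms: none
Why: Tsuji–Trost-type deallylation, in which zerovalent palladium ionises the two unhindered aryl allyl ethers to π-allyl complexes that morpholine captures; the prenyl ether, whose trisubstituted alkene binds palladium poorly, reacts far more slowly, so the reaction is stopped once both allyl groups are gone.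

**Compound list**
1 | methyl vanillate (methyl 4-hydroxy-3-methoxybenzoate) | COC(=O)c1ccc(O)c(OC)c1 | starting material
2 | prenyl bromide (1-bromo-3-methylbut-2-ene) | CC(C)=CCBr | starting material
3 | methyl 3-methoxy-4-[(3-methylbut-2-en-1-yl)oxy]benzoate | COC(=O)c1ccc(OCC=C(C)C)c(OC)c1 | intermediate
4 | methyl methoxyacetate | COCC(=O)OC | starting material
5 | methyl 2-methoxy-3-{3-methoxy-4-[(3-methylbut-2-en-1-yl)oxy]phenyl}-3-oxopropanoate (racemic) | COC(C(=O)OC)C(=O)c1ccc(OCC=C(C)C)c(OC)c1 | intermediate
6 | methyl (E)-2-methoxy-3-{3-methoxy-4-[(3-methylbut-2-en-1-yl)oxy]phenyl}-3-[(trifluoromethylsulfonyl)oxy]prop-2-enoate | CO/C(C(=O)OC)=C(/OS(=O)(=O)C(F)(F)F)c1ccc(OCC=C(C)C)c(OC)c1 | intermediate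
7 | 2,4,6-trihydroxybenzaldehyde | O=Cc1c(O)cc(O)cc1O | starting material
8 | 2,4-bis(allyloxy)-6-hydroxybenzaldehyde | O=Cc1c(O)cc(OCC=C)cc1OCC=C | intermediate
9 | 2,4-bis(allyloxy)-6-(methoxymethoxy)benzaldehyde | COCOc1cc(OCC=C)cc(OCC=C)c1C=O | intermediate
10 | 2,4-bis(allyloxy)-6-(methoxymethoxy)phenyl formate (formed in the flask, not isolated) | COCOc1cc(OCC=C)cc(OCC=C)c1OC=O | intermediate
11 | 2,4-bis(allyloxy)-6-(methoxymethoxy)phenol | COCOc1cc(OCC=C)cc(OCC=C)c1O | intermediate
12 | 1,5-bis(allyloxy)-2-methoxy-3-(methoxymethoxy)benzene | COCOc1cc(OCC=C)cc(OCC=C)c1OC | intermediate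
13 | 3,5-bis(allyloxy)-2-methoxyphenol | COc1c(O)cc(OCC=C)cc1OCC=C | intermediate
14 | methyl (E)-3-[3,5-bis(allyloxy)-2-methoxyphenoxy]-2-methoxy-3-{3-methoxy-4-[(3-methylbut-2-en-1-yl)oxy]phenyl}prop-2-enoate | CO/C(C(=O)OC)=C(/Oc1cc(OCC=C)cc(OCC=C)c1OC)c1ccc(OCC=C(C)C)c(OC)c1 | intermediate
15 | (E)-3-[3,5-bis(allyloxy)-2-methoxyphenoxy]-2-methoxy-3-{3-methoxy-4-[(3-methylbut-2-en-1-yl)oxy]phenyl}prop-2-enoic acid | CO/C(C(=O)O)=C(/Oc1cc(OCC=C)cc(OCC=C)c1OC)c1ccc(OCC=C(C)C)c(OC)c1 | intermediate
16 | (E)-3-[3,5-bis(allyloxy)-2-methoxyphenoxy]-2-methoxy-3-{3-methoxy-4-[(3-methylbut-2-en-1-yl)oxy]phenyl}prop-2-enoyl chloride (formed in the flask, not isolated) | CO/C(C(Cl)=O)=C(/Oc1cc(OCC=C)cc(OCC=C)c1OC)c1ccc(OCC=C(C)C)c(OC)c1 | intermediate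
17 | 5,7-bis(allyloxy)-3,8-dimethoxy-2-{3-methoxy-4-[(3-methylbut-2-en-1-yl)oxy]phenyl}-4H-chromen-4-one | COc1cc(-c2oc3c(OC)c(OCC=C)cc(OCC=C)c3c(=O)c2OC)ccc1OCC=C(C)C | intermediate
18 | 5,7-dihydroxy-3,8-dimethoxy-2-{3-methoxy-4-[(3-methylbut-2-en-1-yl)oxy]phenyl}-4H-chromen-4-one | COc1cc(-c2oc3c(OC)c(O)cc(O)c3c(=O)c2OC)ccc1OCC=C(C)C | target

**Totals.** Total step count: 12. Longest linear sequence: 9 steps (steps 4 to 12, from 7).

**Steps most likely to fail**

1. Step 11. Ring closure may be too slow under neutral activation, and stronger acids would invite loss or migration of the prenyl group and closure onto ring B from Z material (ZnCl2 as a mild additive would only be a change of conditions). The fallback sets out from acid 15 and returns at flavone 17. The acid would be coupled with dimethylamine (EDC·HCl, HOBt, CH2Cl2) to the tertiary amide (E)-3-[3,5-bis(allyloxy)-2-methoxyphenoxy]-2-methoxy-N,N-dimethyl-3-[3-methoxy-4-(prenyloxy)phenyl]prop-2-enamide F1. Electrophilic amide activation (Tf2O, 2-fluoropyridine, CH2Cl2, −78 to 0 °C) should give an O-triflyl iminium ion that the same ring A carbon traps in a Vilsmeier–Haack-type cyclisation, forming 5,7-bis(allyloxy)-4-(dimethyliminio)-3,8-dimethoxy-2-[3-methoxy-4-(prenyloxy)phenyl]chromene triflate F2. Aqueous NaHCO3 would hydrolyse it to 17.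

2. Step 9. Addition of the phenoxide to a tetrasubstituted, donor-substituted β-carbon may be slow, and attack at sulfur (triflyl transfer to the phenoxide, returning the enolate of 5) may compete. The fallback sets out from β-keto ester 5 and phenol 13 and returns at ester 14. 5 would be deoxychlorinated with the Vilsmeier salt made from oxalyl chloride and DMF, buffered with 2,6-lutidine (CH2Cl2, 0 °C to rt), to methyl (E)-3-chloro-2-methoxy-3-[3-methoxy-4-(prenyloxy)phenyl]prop-2-enoate F3, which has no sulfonyl group to be attacked. The caesium phenoxide of 13 (Cs2CO3, DMF, 60 °C, DABCO as nucleophilic catalyst if needed) would then displace chloride by the classical addition–elimination of β-chloro acrylates.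

3. Step 2. Acyl transfer to the electron-rich benzoate may be slow, so that the α-alkoxy enolate self-condenses or decomposes on warming. The fallback sets out from ester 3 and returns at β-keto ester 5. 3 would be saponified (LiOH, aq. THF/MeOH) to 3-methoxy-4-(prenyloxy)benzoic acid F4 and activated with 1,1'-carbonyldiimidazole (THF, rt) to the acyl imidazole (1H-imidazol-1-yl)[3-methoxy-4-(prenyloxy)phenyl]methanone F5. This much better acyl donor would acylate the preformed lithium enolate of 4 (LiN(iPr)2, 2.2 equiv, THF, −78 °C).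

**Further compounds**
F1 | step 11 | (E)-3-[3,5-bis(allyloxy)-2-methoxyphenoxy]-2-methoxy-N,N-dimethyl-3-{3-methoxy-4-[(3-methylbut-2-en-1-yl)oxy]phenyl}prop-2-enamide | CO/C(C(=O)N(C)C)=C(/Oc1cc(OCC=C)cc(OCC=C)c1OC)c1ccc(OCC=C(C)C)c(OC)c1
F2 | step 11 | 5,7-bis(allyloxy)-4-(dimethyliminio)-3,8-dimethoxy-2-{3-methoxy-4-[(3-methylbut-2-en-1-yl)oxy]phenyl}-4H-chromene trifluoromethanesulfonate | C[N+](C)=c1c(OC)c(-c2ccc(OCC=C(C)C)c(OC)c2)oc2c(OC)c(OCC=C)cc(OCC=C)c12.[O-]S(=O)(=O)C(F)(F)F
F3 | step 9 | methyl (E)-3-chloro-2-methoxy-3-{3-methoxy-4-[(3-methylbut-2-en-1-yl)oxy]phenyl}prop-2-enoate | CO/C(C(=O)OC)=C(/Cl)c1ccc(OCC=C(C)C)c(OC)c1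
F4 | step 2 | 3-methoxy-4-[(3-methylbut-2-en-1-yl)oxy]benzoic acid | COc1cc(C(=O)O)ccc1OCC=C(C)C
F5 | step 2 | (1H-imidazol-1-yl){3-methoxy-4-[(3-methylbut-2-en-1-yl)oxy]phenyl}methanone | COc1cc(C(=O)n2ccnc2)ccc1OCC=C(C)C
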